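**Retrosynthetic overview**

1. The target is epicatechin-(4β→8)-epicatechin-(4β→6)-epicatechin, three identical (2R,3R)-flavan-3-ol units. It is cut at the two interflavan bonds (C4 upper → C8 middle, C4 middle → C6 terminal) into one tetra-O-benzyl monomer used three times: as a C8-bromo-capped C4 electrophile, as a C4 thioether with free C8, and as a C8-bromo nucleophile that can react only at C6.
2. Ring C of the monomer is disconnected at C4–C3 and O1–C2, one oxidation level up. At the flavylium (anthocyanidin) level both bonds come from one acid-mediated condensation of a ring A salicylaldehyde with a ring B ω-acetoxyacetophenone.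
3. Enabling feature: in the terminal unit O1 is a phenolic oxygen on C8a of the phloroglucinol ring A, ortho to C4a, which carries C4. C2 carries the catechol ring B and C3 an oxygen, so ring C (O1, C2, C3, C4, C4a, C8a) is a reduced 3-oxygenated 2-arylbenzopyrylium. Its C4 is a salicylaldehyde carbon, and C2/C3 are an aryl ketone carbon and its α-oxygenated carbon.
4. The planar, achiral cation postpones all stereochemistry. Hydride transfer and deacetylation funnel it into a configurationally labile 3-ketone, and one dynamic kinetic hydrogenation then sets C2 and C3 together as cis-(2R,3R).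
5. Order of ring formation: rings A and B are bought as benzenes; ring C is built once (key step) for all three units. Then follow C8 bromination and C4 activation, the 4β→8 coupling, the 4β→6 coupling and global hydrogenolysis.

Key step: step 4

Remark on the chemistry: the sense of induction of the diphosphine/diamine RuCl2 catalyst on the flavan-3-one cannot be predicted with certainty; the antipode that leads to the known laevorotatory (2R,3R) alcohol is meant and is written as the (S)-xylbinap/(S)-daipen complex.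

**Route**

Step 1
Reactants: 1 3,5-bis(benzyloxy)phenol
Product: 2 4,6-bis(benzyloxy)-2-hydroxybenzaldehyde
Conditions: MgCl2, Et3N, (CH2O)n, MeCN, reflux; aq. HCl work-up
Reagents that add atoms: paraformaldehyde (as formaldehyde), C=O
Why: Magnesium-mediated ortho-formylation (Casnati–Skattebøl reaction): the magnesium phenoxide delivers formaldehyde only to a carbon next to the free hydroxyl (the two such carbons of 1 are equivalent) and a second formaldehyde oxidises the hydroxymethyl intermediate, so the aldehyde that becomes C4 sits ortho to the one unprotected oxygen that becomes O1.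

Step 2
Reactants: 3 1-[3,4-bis(benzyloxy)phenyl]ethanone
Product: 4 2-bromo-1-[3,4-bis(benzyloxy)phenyl]ethanone
Conditions: CuBr2 (2 equiv), EtOAc/CHCl3, reflux
Reagents that add atoms: copper dibromide, [Cu+2].[Br-].[Br-]
Why: Selective α-bromination of an aryl methyl ketone through its enol by CuBr2, which should leave the acyl-deactivated ring and the benzyl ethers untouched.

Step 3
Reactants: 4 2-bromo-1-[3,4-bis(benzyloxy)phenyl]ethanone
Product: 5 2-[3,4-bis(benzyloxy)phenyl]-2-oxoethyl acetate
Conditions: KOAc, DMF, rt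
Reagents that add atoms: potassium acetate, CC(=O)[O-].[K+]
Why: SN2 displacement of the primary α-keto bromide by acetate, which installs the oxygen of the future C3 in protected form.

Step 4
Reactants: 2 4,6-bis(benzyloxy)-2-hydroxybenzaldehyde; 5 2-[3,4-bis(benzyloxy)phenyl]-2-oxoethyl acetate
Product: 6 3-acetoxy-5,7-bis(benzyloxy)-2-[3,4-bis(benzyloxy)phenyl]chromenylium chloride (flavylium salt)
Conditions: anhydrous HCl (g), EtOAc, 0 °C then 4 °C, 24–48 h; salt filtered off
Reagents that add atoms: hydrogen chloride, Cl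
Why: Acid-mediated crossed aldol condensation and cyclodehydration, the classical flavylium (anthocyanidin) salt synthesis from a 2-hydroxybenzaldehyde and an ω-acyloxyacetophenone in HCl-saturated ethyl acetate, which is the closest known reaction and matches these substrates directly. The enol of 5, whose only enolisable carbon is the acetoxymethylene (future C3), adds to the protonated aldehyde carbon of 2 (future C4) and water is lost to give the 2-hydroxychalcone cation, which forms the C4–C3 bond. The phenolic oxygen of ring A (future O1) then closes ring C onto the ketone carbon (future C2) by 6-exo-trig hemiketalisation, and loss of a second water aromatises the ring to the benzopyrylium ion, which forms the O1–C2 bond, pulls all preceding equilibria forward and crystallises as the chloride. No stereocentre is created: C2 and C3 are left on purpose as sp2 carbons of a planar achiral cation, so that both are set together by the dynamic reduction of step 6. The step needs chemo- and regioselectivity, and the substrates secure both, because 2 cannot enolise, 5 enolises in one direction only, and 2 has a single free hydroxyl (the other ring A oxygens are benzylated) so that only one heterocycle can close. Aryl benzyl ethers and the acetate are expected to tolerate anhydrous HCl at 0 °C, and should the acetate be lost the 3-hydroxyflavylium ion would lead to the same ketone in step 5.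

Step 5
Reactants: 6 3-acetoxy-5,7-bis(benzyloxy)-2-[3,4-bis(benzyloxy)phenyl]chromenylium chloride
Product: 8 (±)-5,7-bis(benzyloxy)-2-[3,4-bis(benzyloxy)phenyl]chroman-3-one, via enol acetate 7 (not isolated)
Conditions: Hantzsch ester (1.2 equiv), MeCN, 0 °C → rt; then K2CO3, MeOH, 0 °C, argon; AcOH quench
Reagents that add atoms: none
Why: Hydride transfer from the Hantzsch ester to the electrophilic C4 of the pyrylium ring (NADH-type reduction of a flavylium ion) should give enol acetate 7, and Zemplén-type methanolysis frees the enol, which tautomerises to ketone 8; a C2 hydride adduct, if formed, gives the same ketone, so the step is regioconvergent and the new C2 centre is left racemic and labile on purpose.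

Step 6
Reactants: 8 (±)-5,7-bis(benzyloxy)-2-[3,4-bis(benzyloxy)phenyl]chroman-3-one
Product: 9 (2R,3R)-5,7-bis(benzyloxy)-2-[3,4-bis(benzyloxy)phenyl]chroman-3-ol (5,7,3',4'-tetra-O-benzyl-(−)-epicatechin)
Conditions: H2 (20 atm), RuCl2[(S)-xylbinap][(S)-daipen] (1 mol%), t-BuOK (10 mol%), i-PrOH/THF, 25 °C
Reagents that add atoms: none
Why: Noyori asymmetric hydrogenation with dynamic kinetic resolution: C2 (benzylic, α to the ketone and to O1) should epimerise through the enolate faster than the ketone is reduced, and the chiral RuH/NH catalyst hydrogenates one C2 enantiomer from the face opposite the 2-aryl group, so that C2 and C3 emerge together as the cis-(2R,3R) alcohol, as in the dynamic hydrogenations of 2-aryl- and 2-alkoxycyclohexanones and in line with the cis preference of hydride additions to this ketone.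

Step 7
Reactants: 9 5,7,3',4'-tetra-O-benzyl-(−)-epicatechin
Product: 10 (2R,3R)-5,7-bis(benzyloxy)-2-[3,4-bis(benzyloxy)phenyl]-8-bromochroman-3-ol (8-bromo-tetra-O-benzylepicatechin)
Conditions: NBS (1.0 equiv), CH2Cl2, −40 °C → 0 °C
Reagents that add atoms: N-bromosuccinimide, O=C1CCC(=O)N1Br
Why: Electrophilic aromatic bromination, which on 5,7-di-O-benzyl flavan-3-ols goes to C8 (ortho to O1, para to the C5 oxygen) and not to the more hindered C6 between two benzyloxy groups, and which touches no stereocentre.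

Step 8
Reactants: 10 8-bromo-tetra-O-benzylepicatechin
Product: 11 8-bromo-4β-(2-ethoxyethoxy)-5,7,3',4'-tetra-O-benzylepicatechin (2,3-cis-3,4-trans)
Conditions: DDQ (2 equiv), 2-ethoxyethanol (5 equiv), CH2Cl2, rt
Reagents that add atoms: 2-ethoxyethanol, CCOCCO
Why: DDQ oxidation of the benzylic C4 position (hydride abstraction to the ring A stabilised C4 cation) with trapping by the alcohol, which should enter trans to the C3 hydroxyl and the C2 aryl group and so give the 4β ether.

Step 9
Reactants: 9 5,7,3',4'-tetra-O-benzyl-(−)-epicatechin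
Product: 12 4β-(2-ethoxyethoxy)-5,7,3',4'-tetra-O-benzylepicatechin (2,3-cis-3,4-trans)
Conditions: DDQ (2 equiv), 2-ethoxyethanol (5 equiv), CH2Cl2, rt
Reagents that add atoms: 2-ethoxyethanol, CCOCCO
Why: The same DDQ benzylic oxidation with alcohol trapping as in step 8, with the 4β configuration again set by attack anti to the 3-OH and the 2-aryl group.

Step 10
Reactants: 12 4β-(2-ethoxyethoxy)-5,7,3',4'-tetra-O-benzylepicatechin
Product: 13 4β-(benzylsulfanyl)-5,7,3',4'-tetra-O-benzylepicatechin (2,3-cis-3,4-trans)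
Conditions: BnSH (5 equiv), BF3·OEt2 (cat.), CH2Cl2, −78 → −20 °C
Reagents that add atoms: phenylmethanethiol (benzyl mercaptan), SCc1ccccc1
Why: Lewis acid thiolysis: BF3 ionises the C4 ether and the soft thiol, in excess, should capture the cation from the β face (trans to 3-OH) faster than C8 of a second molecule can, giving a 4β thioether that is inert to hard Lewis acids.

Step 11
Reactants: 11 8-bromo-4β-(2-ethoxyethoxy)-tetra-O-benzylepicatechin; 13 4β-(benzylsulfanyl)-tetra-O-benzylepicatechin
Product: 14 [8-bromo-5,7,3',4'-tetra-O-benzylepicatechin]-(4β→8)-[4β-(benzylsulfanyl)-5,7,3',4'-tetra-O-benzylepicatechin]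
Conditions: BF3·OEt2 (cat.), CH2Cl2, −78 → −30 °C; 13 in slight excess
Reagents that add atoms: none
Why: Friedel–Crafts-type flavan-4-yl cation coupling (the standard interflavan bond formation): BF3 ionises only the C4–O bond of 11, whose C8 bromine prevents self-condensation, and C8 of 13 (the most nucleophilic ring A position) should attack the cation anti to the 3-OH, setting the new C4 centre as 4β while the C4–S bond of 13 stays intact.

Step 12
Reactants: 14 bromo-capped dimer thioether; 10 8-bromo-tetra-O-benzylepicatechin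
Product: 15 [8-bromo-5,7,3',4'-tetra-O-benzylepicatechin]-(4β→8)-[5,7,3',4'-tetra-O-benzylepicatechin]-(4β→6)-[8-bromo-5,7,3',4'-tetra-O-benzylepicatechin]
Conditions: AgBF4 (2 equiv), 10 (3 equiv), THF, 0 °C → rt, dark
Reagents that add atoms: none
Why: Thiophilic activation of the C4 thioether: AgBF4 removes the benzylthio group as the silver thiolate and the middle-unit C4 cation should be captured by 10, whose C8 is blocked by bromine so that only C6 can react (4→6 bond), again from the β face to give the 3,4-trans (4β) centre.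

Step 13
Reactants: 15 dodeca-O-benzyl dibromo trimer
Product: 16 epicatechin-(4β→8)-epicatechin-(4β→6)-epicatechin (CNP0178679.3)
Conditions: H2 (1 atm), Pd(OH)2/C, Et3N (2.2 equiv), THF/MeOH/H2O, rt
Reagents that add atoms: none
Why: Hydrogenolysis over Pd(OH)2/C should cleave all twelve aryl benzyl ethers and both aryl C–Br bonds in one operation, with Et3N taking up the HBr so that the acid-labile interflavan bonds and all eight stereocentres stay untouched.

**Compound list**

1 | 3,5-bis(benzyloxy)phenol | Oc1cc(OCc2ccccc2)cc(OCc2ccccc2)c1 | starting material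
2 | 4,6-bis(benzyloxy)-2-hydroxybenzaldehyde | O=Cc1c(O)cc(OCc2ccccc2)cc1OCc1ccccc1 | intermediate
3 | 1-[3,4-bis(benzyloxy)phenyl]ethanone | CC(=O)c1ccc(OCc2ccccc2)c(OCc2ccccc2)c1 | starting material
4 | 2-bromo-1-[3,4-bis(benzyloxy)phenyl]ethanone | BrCC(=O)c1ccc(OCc2ccccc2)c(OCc2ccccc2)c1 | intermediate
5 | 2-[3,4-bis(benzyloxy)phenyl]-2-oxoethyl acetate | CC(=O)OCC(=O)c1ccc(OCc2ccccc2)c(OCc2ccccc2)c1 | intermediate
6 | 3-acetoxy-5,7-bis(benzyloxy)-2-[3,4-bis(benzyloxy)phenyl]chromenylium chloride | CC(=O)Oc1cc2c(OCc3ccccc3)cc(OCc3ccccc3)cc2[o+]c1-c1ccc(OCc2ccccc2)c(OCc2ccccc2)c1.[Cl-] | intermediate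
7 | 5,7-bis(benzyloxy)-2-[3,4-bis(benzyloxy)phenyl]-4H-chromen-3-yl acetate (not isolated) | CC(=O)OC1=C(c2ccc(OCc3ccccc3)c(OCc3ccccc3)c2)Oc2cc(OCc3ccccc3)cc(OCc3ccccc3)c2C1 | intermediate
8 | (±)-5,7-bis(benzyloxy)-2-[3,4-bis(benzyloxy)phenyl]chroman-3-one (C2 racemic and labile) | O=C1Cc2c(OCc3ccccc3)cc(OCc3ccccc3)cc2OC1c1ccc(OCc2ccccc2)c(OCc2ccccc2)c1 | intermediate
9 | (2R,3R)-5,7-bis(benzyloxy)-2-[3,4-bis(benzyloxy)phenyl]chroman-3-ol (tetra-O-benzyl-(−)-epicatechin) | O[C@@H]1Cc2c(OCc3ccccc3)cc(OCc3ccccc3)cc2O[C@@H]1c1ccc(OCc2ccccc2)c(OCc2ccccc2)c1 | intermediate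
10 | (2R,3R)-5,7-bis(benzyloxy)-2-[3,4-bis(benzyloxy)phenyl]-8-bromochroman-3-ol | O[C@@H]1Cc2c(OCc3ccccc3)cc(OCc3ccccc3)c(Br)c2O[C@@H]1c1ccc(OCc2ccccc2)c(OCc2ccccc2)c1 | intermediate
11 | 8-bromo-4β-(2-ethoxyethoxy)-5,7,3',4'-tetra-O-benzylepicatechin | O[C@@H]1[C@@H](OCCOCC)c2c(OCc3ccccc3)cc(OCc3ccccc3)c(Br)c2O[C@@H]1c1ccc(OCc2ccccc2)c(OCc2ccccc2)c1 | intermediate
12 | 4β-(2-ethoxyethoxy)-5,7,3',4'-tetra-O-benzylepicatechin | O[C@@H]1[C@@H](OCCOCC)c2c(OCc3ccccc3)cc(OCc3ccccc3)cc2O[C@@H]1c1ccc(OCc2ccccc2)c(OCc2ccccc2)c1 | intermediate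
13 | 4β-(benzylsulfanyl)-5,7,3',4'-tetra-O-benzylepicatechin | O[C@@H]1[C@@H](SCc2ccccc2)c2c(OCc3ccccc3)cc(OCc3ccccc3)cc2O[C@@H]1c1ccc(OCc2ccccc2)c(OCc2ccccc2)c1 | intermediate
14 | [8-bromo-tetra-O-benzylepicatechin]-(4β→8)-[4β-(benzylsulfanyl)-tetra-O-benzylepicatechin] | c1ccccc1COc1cc(OCc3ccccc3)c2c(c1Br)O[C@H](c1ccc(OCc3ccccc3)c(OCc3ccccc3)c1)[C@H](O)[C@H]2c1c(OCc3ccccc3)cc(OCc3ccccc3)c2c1O[C@H](c1ccc(OCc3ccccc3)c(OCc3ccccc3)c1)[C@H](O)[C@H]2SCc1ccccc1 | intermediate
15 | [8-bromo-tetra-O-benzylepicatechin]-(4β→8)-[tetra-O-benzylepicatechin]-(4β→6)-[8-bromo-tetra-O-benzylepicatechin] | c1ccccc1COc1cc(OCc3ccccc3)c2c(c1Br)O[C@H](c1ccc(OCc3ccccc3)c(OCc3ccccc3)c1)[C@H](O)[C@H]2c1c(OCc3ccccc3)cc(OCc3ccccc3)c2c1O[C@H](c1ccc(OCc3ccccc3)c(OCc3ccccc3)c1)[C@H](O)[C@H]2c1c(OCc3ccccc3)c(Br)c2c(c1OCc1ccccc1)C[C@@H](O)[C@@H](c1ccc(OCc3ccccc3)c(OCc3ccccc3)c1)O2 | intermediate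
16 | epicatechin-(4β→8)-epicatechin-(4β→6)-epicatechin (CNP0178679.3) | Oc1cc(O)c2c(c1)O[C@H](c1ccc(O)c(O)c1)[C@H](O)[C@H]2c1c(O)cc(O)c2c1O[C@H](c1ccc(O)c(O)c1)[C@H](O)[C@H]2c1c(O)cc2c(c1O)C[C@@H](O)[C@@H](c1ccc(O)c(O)c1)O2 | target

**Count**

Total step count: 13. Longest linear sequence: 10 steps (steps 2, 3, 4, 5, 6, 9, 10, 11, 12, 13).

**Three steps most likely to fail**

Step 4 (key step). Benzyl groups on the very electron-rich ring A may be lost or migrate from oxygen to carbon during the long exposure to anhydrous HCl, and the condensation may stall at the chalcone or hemiketal stage. The fallback forms the same two bonds under base, without acid, and sets out from 2. Aldehyde 2 and commercial (E)-1,2-bis(benzyloxy)-4-(2-nitrovinyl)benzene F1 with DABCO (MeCN, 40 °C) should undergo oxa-Michael addition, Henry reaction and dehydration to racemic 5,7-bis(benzyloxy)-2-[3,4-bis(benzyloxy)phenyl]-3-nitro-2H-chromene F2. NaBH4 (THF/MeOH, 0 °C) should reduce the nitroalkene to 5,7-bis(benzyloxy)-2-[3,4-bis(benzyloxy)phenyl]-3-nitrochroman F3. A Nef reaction (NaOMe, then aqueous TiCl3/NH4OAc) should then give ketone 8, where the route is rejoined.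

Step 6. Epimerisation at C2 may be slow compared with hydrogenation, so that the dynamic resolution is incomplete, or the base-sensitive ketone may be consumed by enolate side reactions. The fallback replaces catalyst control by substrate control plus resolution and sets out from 8. LiBH(s-Bu)3 (THF, −78 °C) should add hydride anti to the 2-aryl group and give racemic cis-5,7-bis(benzyloxy)-2-[3,4-bis(benzyloxy)phenyl]chroman-3-ol F4. This is resolved by preparative chromatography on a chiral stationary phase; the laevorotatory (2R,3R) enantiomer is 9, where the route is rejoined. At most half of the material is used.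

Step 12. Attack of the flanked C6 of 10 on the bulky dimeric cation may be slow, so that the cation is consumed by self-condensation through the free C6 positions of 14 or by elimination. The fallback reverses the order of assembly: the hindered 4→6 bond is made first between two monomers, with an iodine cap that can be removed beside bromine. It sets out from 12 and 10. NIS (CH2Cl2, −40 °C) should iodinate 12 at C8 to give 8-iodo-4β-(2-ethoxyethoxy)-tetra-O-benzylepicatechin F5. F5 and an excess of 10 with BF3·OEt2 (CH2Cl2, −78 °C) should give [8-iodo-tetra-O-benzylepicatechin]-(4β→6)-[8-bromo-tetra-O-benzylepicatechin] F6. i-PrMgCl·LiCl (THF, −40 °C, excess to deprotonate both hydroxyls; then MeOH) should exchange only the iodide and give [tetra-O-benzylepicatechin]-(4β→6)-[8-bromo-tetra-O-benzylepicatechin] F7, which has a free C8 on its upper unit. F7 and 11 with BF3·OEt2 (CH2Cl2, −78 °C) should then give 15, where the route is rejoined.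

**Further compounds**

F1 | step 4 | (E)-1,2-bis(benzyloxy)-4-(2-nitrovinyl)benzene (purchased) | [O-][N+](=O)/C=C/c1ccc(OCc2ccccc2)c(OCc2ccccc2)c1
F2 | step 4 | 5,7-bis(benzyloxy)-2-[3,4-bis(benzyloxy)phenyl]-3-nitro-2H-chromene (racemic) | [O-][N+](=O)C1=Cc2c(OCc3ccccc3)cc(OCc3ccccc3)cc2OC1c1ccc(OCc2ccccc2)c(OCc2ccccc2)c1
F3 | step 4 | 5,7-bis(benzyloxy)-2-[3,4-bis(benzyloxy)phenyl]-3-nitrochroman (mixture of stereoisomers) | [O-][N+](=O)C1Cc2c(OCc3ccccc3)cc(OCc3ccccc3)cc2OC1c1ccc(OCc2ccccc2)c(OCc2ccccc2)c1
F4 | step 6 | racemic cis-5,7-bis(benzyloxy)-2-[3,4-bis(benzyloxy)phenyl]chroman-3-ol (both enantiomers written) | O[C@@H]1Cc2c(OCc3ccccc3)cc(OCc3ccccc3)cc2O[C@@H]1c1ccc(OCc2ccccc2)c(OCc2ccccc2)c1.O[C@H]1Cc2c(OCc3ccccc3)cc(OCc3ccccc3)cc2O[C@H]1c1ccc(OCc2ccccc2)c(OCc2ccccc2)c1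
F5 | step 12 | 8-iodo-4β-(2-ethoxyethoxy)-5,7,3',4'-tetra-O-benzylepicatechin | O[C@@H]1[C@@H](OCCOCC)c2c(OCc3ccccc3)cc(OCc3ccccc3)c(I)c2O[C@@H]1c1ccc(OCc2ccccc2)c(OCc2ccccc2)c1
F6 | step 12 | [8-iodo-tetra-O-benzylepicatechin]-(4β→6)-[8-bromo-tetra-O-benzylepicatechin] | c1ccccc1COc1cc(OCc3ccccc3)c2c(c1I)O[C@H](c1ccc(OCc3ccccc3)c(OCc3ccccc3)c1)[C@H](O)[C@H]2c1c(OCc3ccccc3)c(Br)c2c(c1OCc1ccccc1)C[C@@H](O)[C@@H](c1ccc(OCc3ccccc3)c(OCc3ccccc3)c1)O2
F7 | step 12 | [tetra-O-benzylepicatechin]-(4β→6)-[8-bromo-tetra-O-benzylepicatechin] | c1ccccc1COc1cc(OCc3ccccc3)c2c(c1)O[C@H](c1ccc(OCc3ccccc3)c(OCc3ccccc3)c1)[C@H](O)[C@H]2c1c(OCc3ccccc3)c(Br)c2c(c1OCc1ccccc1)C[C@@H](O)[C@@H](c1ccc(OCc3ccccc3)c(OCc3ccccc3)c1)O2
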